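**Remark on the chemistry:** the target has no stereocentre. It is taken as the 2-hydroxy-1,4-benzoquinone tautomer written in its SMILES, into which the hydroxy-ortho-quinone tautomer 12 is expected to pass spontaneously.

**Numbers used throughout:** 1 veratrole; 2 1-bromoicosane; 3 (2,3-dimethoxyphenyl)lithium; 4 3-icosylveratrole; 5 3-icosylcatechol; 6 methanol; 7 3-icosyl-1,2-benzoquinone; 8 3-icosyl-5-methoxycatechol; 9 3-icosyl-5-methoxy-1,2-benzoquinone; 10 3-icosyl-4,5-dimethoxycatechol; 11 3-icosyl-4,5-dimethoxy-1,2-benzoquinone; 12 4-hydroxy-3-icosyl-5-methoxy-1,2-benzoquinone; 13 irisoquin D.

## Analysis of the target

Irisoquin D (13) is a single six-membered 1,4-benzoquinone ring carrying one unbranched C20 chain. The ring is numbered C1(=O), C2(OH), C3(icosyl), C4(=O), C5(OMe), C6(H). There is no stereocentre and no double-bond geometry to set, so the problem is one of regiochemistry only.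

Four of the six ring carbons carry oxygen. The C2 hydroxyl is a vinylogous acid chelated to the C1 carbonyl, and the C5 methoxy group is a vinylogous ester that exchanges under acid or base. The hydroxyquinone is also sensitive to reductants and to strong nucleophiles, so the quinone should be unveiled late and under mild conditions.

The difficulty lies in telling apart the two non-carbonyl oxygens at C2 and C5, which sit in nearly equivalent positions across the ring. The hydroxyl must end up next to the chain and the methyl ether next to C6–H. The waxy, poorly soluble C20 chain is a practical burden that calls for a short route with few purifications.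

The strategy rests on the para relationships C1/C4 and C2/C5. In the ortho-quinone 7, which has carbonyls at C1 and C2 and the chain at C3, carbons C4 and C5 are the two conjugate (β) positions. Both missing oxygens can therefore be delivered there by methanol (6) to a simple 3-alkylcatechol (5). The crowding of the C4 oxygen between the chain and the C5 oxygen is what later distinguishes OH from OMe.

## Retrosynthetic reasoning

**From 13 to 11.** Compound 13 is the para-quinone tautomer of the hydroxy-ortho-quinone 12, and 12 is the dimethoxy-ortho-quinone 11 with the methyl group at the C4 oxygen replaced by hydrogen. The backward operation therefore turns the C4 hydroxyl into a methoxy group. This makes the C4 and C5 oxygens alike, so both can come from 6, and it converts the para-quinone into an ortho-quinone that maps onto a catechol. Forward, aqueous acid must hydrolyse the C4–OMe vinylogous ester and leave the C5–OMe in place. The twisting of the crowded C4 methoxy group out of conjugation is expected to provide this selectivity.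

**From 11 to 5 and 6.** The C4–O and C5–O bonds are cut. They are chosen because C4 and C5 are the β-carbons of the two enone units of ortho-quinone 7, so each bond forms with natural polarity from the nucleophilic oxygen of 6. Cutting C1–O or C2–O instead would call for oxygenation at carbons that are not electrophilic in any simple quinone. The gain is large: two heteroatom bonds are removed in one operation, leaving catechol 5 with a single carbon substituent. Forward, one flask must perform three two-electron oxidations and two conjugate additions by way of 7, 8, 9 and 10. Attack at C6 and coupling between the quinones and the catechols must be avoided.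

**From 5 to 4.** The two phenolic hydrogens are replaced by methyl groups. The methyl ethers are needed one stage earlier as directing groups and as protection against a strong base. Forward, a Lewis acid must cleave both aryl methyl ethers of 4, and the saturated chain is inert to it.

**From 4 to 1 and 2.** The bond between ring carbon C3 and the first chain carbon is cut. C3 lies ortho to a methoxy group, so directed metalation of the symmetrical arene 1 makes it a nucleophile (3) at the only type of position available. The chain then needs only to be the primary alkyl electrophile 2. A Friedel–Crafts disconnection at the same bond would direct the chain para to oxygen, that is to the wrong carbon. The gain is two cheap commercial components.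

## Alternatives that were turned down

Alternative 1: Dötz benzannulation.
- Disconnection: the ring is cut at C3–C4, C1–C2 and C1–C6. C4, C5 and C6 come from the carbene complex pentacarbonyl[methoxy(1-methoxyvinyl)carbene]chromium A1. C2 and C3 come from the alkynyl boronate 2-(docos-1-yn-1-yl)-4,4,5,5-tetramethyl-1,3,2-dioxaborolane A2. C1 comes from one CO ligand of A1.
- Forward key step: heating A1 with A2 would bring about alkyne insertion, CO insertion and electrocyclisation. The product would be the phenol 3-icosyl-4,5-dimethoxy-2-(4,4,5,5-tetramethyl-1,3,2-dioxaborolan-2-yl)phenol A3, in which boron marks the future C2 hydroxyl.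
- For it: every substituent is placed by the connectivity of the components. The C2 and C5 oxygens of A3 are different from the start (boron against methyl ether), so oxidation of the para-methoxyphenol unit and of the C–B bond would reach 13 without any selective ether cleavage. On that point it is stronger than the chosen route.
- Against it: the chromium is stoichiometric. A1 needs two air-sensitive steps of its own before the annulation. A2 needs a C22 terminal alkyne and a borylation. The quinone boronate has to survive two oxidations. The count is about six to seven steps.
- Comparison: if the C–B bond of A3 were oxidised first, the product would be 10, an intermediate the chosen route reaches from commodity chemicals in three steps. The chosen strategy gives up built-in regiocontrol for a four-step, metal-free sequence on a bought aromatic ring.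

Alternative 2: oxalate double Claisen annulation.
- Disconnection: C3–C4 and C5–C6 are cut. C4 and C5 come from an oxalate diester, and C6, C1, C2 and C3 from tetracosane-2,3-dione A4.
- Forward key step: under alkoxide base the methyl group of A4 and then its chain-bearing methylene would each acylate one ester carbon. This would close the ring directly as 2,5-dihydroxy-3-icosyl-1,4-benzoquinone A5.
- For it: the ring and all four oxygens arrive in one redox-neutral step with no oxidant. On redox economy it is stronger than the chosen route.
- Against it: A4 is not commercial and needs a regiodefined synthesis of its own. Aliphatic 1,2-diketones self-condense readily under alkoxide. The second Claisen has to form a bond at the hindered methylene. A5 still has two hydroxyls, so a selective mono-methylation at C5 remains.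
- Comparison: with the synthesis of A4 the count is about five steps, and the key step is much less secure than a conjugate addition to a quinone. The chosen strategy builds no ring at all and puts its single differentiation step on a substrate whose crowding at C4 does the selecting.

Alternative 3: Moore ring expansion.
- Disconnection: the C4–C5 bond is cut and the ring contracted to the racemic cyclobutenone 4-hydroxy-2-icosyl-3-isopropoxy-4-(methoxyethynyl)cyclobut-2-en-1-one A6. A6 is assembled from a squarate diester by successive additions of a C20 organometallic and a metalated alkoxyalkyne.
- Forward key step: heating A6 in toluene or xylene would open the four-membered ring to a vinylketene, which closes onto the alkyne. Hydrogen transfer would then give 3-icosyl-2-isopropoxy-5-methoxy-1,4-benzoquinone A7.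
- For it: the substitution pattern is programmed by the order of the additions. The C2 and C5 oxygens of A7 carry different alkyl groups, so the secondary ether of A7 can be cleaved without ambiguity. On regiochemical certainty it is stronger than the chosen route.
- Against it: two cryogenic organometallic additions are needed, one with an unstable and hazardous alkoxyacetylide. Mono-addition and the site of the second addition must be controlled. Five-membered ring closure competes in the thermolysis of A6. With the final dealkylation of A7 the count is about five steps.
- Comparison: the chosen strategy accepts one selectivity question (which ether hydrolyses) that A7 would not pose. In return it uses only veratrole, an alkyl bromide and methanol, with no sensitive reagent after the first step.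

Key step: step 3

## Route

Step 1
Reactants: 1 veratrole (1,2-dimethoxybenzene); 2 1-bromoicosane
Product: 4 1-icosyl-2,3-dimethoxybenzene (3-icosylveratrole), via (2,3-dimethoxyphenyl)lithium 3 (not isolated)
Conditions: n-BuLi, TMEDA, THF, 0 °C to rt; then 2, THF, rt to 50 °C
Reagents that add atoms: none
Why: Directed ortho-metalation: the methoxy groups of 1 steer n-BuLi/TMEDA to the position next to oxygen (both such positions are equivalent), and aryllithium 3 is alkylated by the primary bromide 2 in an SN2 reaction, as in known preparations of 3-alkylveratroles. A slight excess of 3 over 2 should consume the bromide, and surplus 1 is removed by distillation.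

Step 2
Reactants: 4 1-icosyl-2,3-dimethoxybenzene
Product: 5 3-icosylbenzene-1,2-diol (3-icosylcatechol)
Conditions: BBr3, CH2Cl2, −78 °C to rt; then H2O
Reagents that add atoms: none
Why: BBr3 coordinates each ether oxygen and bromide cleaves the O–CH3 bond by SN2 attack at methyl, the standard aryl methyl ether cleavage; the saturated chain is inert and the cyclic aryl borate is hydrolysed on work-up. Compound 5 is kept under argon because 3-alkylcatechols autoxidise.

Step 3
Reactants: 5 3-icosylcatechol; 6 methanol
Product: 11 3-icosyl-4,5-dimethoxy-1,2-benzoquinone, via 3-icosyl-1,2-benzoquinone 7 (not isolated), via 3-icosyl-5-methoxycatechol 8 (not isolated), via 3-icosyl-5-methoxy-1,2-benzoquinone 9 (not isolated), via 3-icosyl-4,5-dimethoxycatechol 10 (not isolated)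
Conditions: graphite anode, platinum cathode, divided cell, NaOAc (0.2 M), MeOH/THF, rt, controlled anode potential (about +0.45 V vs SCE), about 6 F/mol
Reagents that add atoms: methanol (compound 6), CO
Why: Anodic two-electron oxidation of 5, buffered by acetate, gives ortho-quinone 7, whose C5, the less hindered β-carbon of an enone unit, takes up methanol in a 1,4-addition; enolisation gives catechol 8, which is more electron-rich than 5 and is oxidised at once to 9. In 9 the C5 methoxy group turns the C1 carbonyl into a vinylogous ester, so the only electrophilic enone left is O=C2–C3=C4 and the second methanol adds at C4 to give 10, which loses two more electrons to give 11; six electrons per molecule are passed in all and the protons are reduced to hydrogen in the cathode chamber. The closest known reaction type is the anodic methoxylation of catechol and of 3-substituted catechols to 4,5-dimethoxy-1,2-benzoquinones, an ECECE sequence of electron transfers and Michael additions. No ring is closed and no stereocentre is formed. The step needs site selectivity for C4 and C5 over C6 and chemoselectivity for methanol over the catechols as nucleophile: C6 is reachable only by 1,6-addition in 7 and is the nucleophilic α-carbon of a vinylogous ester in 9, the chain on C3 blocks neither β-carbon, and methanol as solvent in large excess at low substrate concentration should outrun coupling of 5, 8 or 10 with the quinones. Were the first addition to take place at C4, the second would be steered to C5 by the same vinylogous ester argument, so both orders converge on 11. The two vinylogous ester units of 11 deactivate it towards a third addition, and the divided cell keeps 11 away from the cathode, where it would be reduced back to 10.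

Step 4
Reactants: 11 3-icosyl-4,5-dimethoxy-1,2-benzoquinone
Product: 13 irisoquin D (2-hydroxy-3-icosyl-5-methoxy-1,4-benzoquinone), via 4-hydroxy-3-icosyl-5-methoxy-1,2-benzoquinone 12 (not isolated)
Conditions: HClO4 (70% aq.), THF/H2O, 0 °C to rt
Reagents that add atoms: water, O
Why: Acid-catalysed addition–elimination at a vinylogous ester: water adds to C4 of the protonated quinone and methanol is expelled, the known hydrolysis of 4,5-dimethoxy-1,2-benzoquinones to 2-hydroxy-5-methoxy-1,4-benzoquinones, after which 12 tautomerises to the chelated para-quinone 13. C4 is expected to react before C5 because its methoxy group is forced out of the ring plane by the chain and the C5 methoxy group, which weakens its donation and makes C4 the more electrophilic carbon, and because the product keeps the unhindered, fully conjugated C5 ether.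

## Compound list

1 | veratrole (1,2-dimethoxybenzene) | COc1ccccc1OC | starting material
2 | 1-bromoicosane | CCCCCCCCCCCCCCCCCCCCBr | starting material
3 | (2,3-dimethoxyphenyl)lithium | [Li]c1cccc(OC)c1OC | intermediate (not isolated)
4 | 1-icosyl-2,3-dimethoxybenzene (3-icosylveratrole) | CCCCCCCCCCCCCCCCCCCCc1cccc(OC)c1OC | intermediate
5 | 3-icosylbenzene-1,2-diol (3-icosylcatechol) | CCCCCCCCCCCCCCCCCCCCc1cccc(O)c1O | intermediate
6 | methanol | CO | starting material
7 | 3-icosyl-1,2-benzoquinone | CCCCCCCCCCCCCCCCCCCCC1=CC=CC(=O)C1=O | intermediate (not isolated)
8 | 3-icosyl-5-methoxybenzene-1,2-diol (3-icosyl-5-methoxycatechol) | CCCCCCCCCCCCCCCCCCCCc1cc(OC)cc(O)c1O | intermediate (not isolated)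
9 | 3-icosyl-5-methoxy-1,2-benzoquinone | CCCCCCCCCCCCCCCCCCCCC1=CC(OC)=CC(=O)C1=O | intermediate (not isolated)
10 | 3-icosyl-4,5-dimethoxybenzene-1,2-diol (3-icosyl-4,5-dimethoxycatechol) | CCCCCCCCCCCCCCCCCCCCc1c(OC)c(OC)cc(O)c1O | intermediate (not isolated)
11 | 3-icosyl-4,5-dimethoxy-1,2-benzoquinone | CCCCCCCCCCCCCCCCCCCCC1=C(OC)C(OC)=CC(=O)C1=O | intermediate
12 | 4-hydroxy-3-icosyl-5-methoxy-1,2-benzoquinone | CCCCCCCCCCCCCCCCCCCCC1=C(O)C(OC)=CC(=O)C1=O | intermediate (not isolated)
13 | irisoquin D (2-hydroxy-3-icosyl-5-methoxy-1,4-benzoquinone) | CCCCCCCCCCCCCCCCCCCCC1=C(O)C(=O)C=C(OC)C1=O | target

## Step count and least certain steps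

Total step count: 4. Longest linear sequence: 4 steps (1 → 4 → 5 → 11 → 13).

**Step 3 (key step).**
- What may go wrong: the electrogenerated quinones 7 and 9 may couple with the electron-rich catechols 5, 8 and 10 instead of with methanol. This would deposit oligomer films that passivate the anode. The C20 chain makes the substrate poorly soluble and surface-active in the methanolic electrolyte, which makes this worse. A second possible failure is 1,6-attack of methanol at C6 of 7.
- Fallback: the electrode is abandoned and the same six-electron oxidation is run with a stoichiometric chemical oxidant. Catechol 5 is added slowly to a stirred suspension of NaIO3 in MeOH with CH2Cl2 as co-solvent at rt. The oxidant is then always in excess over the catechol, which disfavours quinone–catechol coupling, and neither electrolyte nor electrode surface is involved. This is the known iodate-mediated conversion of catechols into 4,5-dimethoxy-1,2-benzoquinones. It sets out from 5 and comes back to the route at 11. It makes no compound outside the compound list, which is recorded below as F0.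

**Step 4.**
- What may go wrong: site selectivity in the hydrolysis may be lost, with water attacking C5 instead of C4, or both vinylogous esters may be hydrolysed.
- Fallback: selective hydrolysis is not relied on. Both ethers of 11 are hydrolysed deliberately (aq. H2SO4, 1,4-dioxane, 60 °C) to 2,5-dihydroxy-3-icosyl-1,4-benzoquinone F1, which has the same structure as A5. The ether is then put back by acid-catalysed etherification (MeOH, cat. H2SO4, rt). The C5 hydroxyl, flanked only by C6–H, should react faster than the C2 hydroxyl buried between chain and carbonyl, and the reaction is stopped at the mono-ether. This sets out from 11 and comes back at 13.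

**Step 1.**
- What may go wrong: SN2 substitution of the hindered aryllithium on a long-chain primary bromide may be slow. It then competes with E2 elimination and with lithium–bromine exchange followed by Wurtz coupling. Leftover bromide is hard to separate from the equally non-polar product.
- Fallback: the type of electrophile is changed. Aryllithium 3 is added at −78 °C to icosanal F2, a fast 1,2-addition, to give racemic 1-(2,3-dimethoxyphenyl)icosan-1-ol F3. Its benzylic hydroxyl is then removed by ionic hydrogenation (Et3SiH, TFA, CH2Cl2, 0 °C to rt). This sets out from 3 (made from 1 as in step 1) and comes back at 4.

## Further compounds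

F0 | step 3 | none | none
F1 | step 4 | 2,5-dihydroxy-3-icosyl-1,4-benzoquinone | CCCCCCCCCCCCCCCCCCCCC1=C(O)C(=O)C=C(O)C1=O
F2 | step 1 | icosanal | CCCCCCCCCCCCCCCCCCCC=O
F3 | step 1 | 1-(2,3-dimethoxyphenyl)icosan-1-ol (racemic) | CCCCCCCCCCCCCCCCCCCC(O)c1cccc(OC)c1OC
A1 | alternative 1 | pentacarbonyl[methoxy(1-methoxyvinyl)carbene]chromium | COC(=C)C(OC)=[Cr](=C=O)(=C=O)(=C=O)(=C=O)=C=O
A2 | alternative 1 | 2-(docos-1-yn-1-yl)-4,4,5,5-tetramethyl-1,3,2-dioxaborolane | CCCCCCCCCCCCCCCCCCCCC#CB1OC(C)(C)C(C)(C)O1
A3 | alternative 1 | 3-icosyl-4,5-dimethoxy-2-(4,4,5,5-tetramethyl-1,3,2-dioxaborolan-2-yl)phenol | CCCCCCCCCCCCCCCCCCCCc1c(B2OC(C)(C)C(C)(C)O2)c(O)cc(OC)c1OC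
A4 | alternative 2 | tetracosane-2,3-dione | CCCCCCCCCCCCCCCCCCCCCC(=O)C(C)=O
A5 | alternative 2 | 2,5-dihydroxy-3-icosyl-1,4-benzoquinone | CCCCCCCCCCCCCCCCCCCCC1=C(O)C(=O)C=C(O)C1=O
A6 | alternative 3 | 4-hydroxy-2-icosyl-3-isopropoxy-4-(methoxyethynyl)cyclobut-2-en-1-one (racemic) | CCCCCCCCCCCCCCCCCCCCC1=C(OC(C)C)C(O)(C#COC)C1=O
A7 | alternative 3 | 3-icosyl-2-isopropoxy-5-methoxy-1,4-benzoquinone | CCCCCCCCCCCCCCCCCCCCC1=C(OC(C)C)C(=O)C=C(OC)C1=O
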